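- At the reading time of 50 min I wanted the target in beta, gamma, delta and epsilon, each charged with partner at 0.700 of the starting material and differing in temperature.

| flask | starting material | partner | temperature | remark | time |
|---|---|---|---|---|---|
| east | 20 mM | 7 mM | 55 °C | run made earlier |  |
| north | 20 mM | 10 mM | 88 °C | run made earlier |  |
| south | 30 mM | 14 mM | 55 °C | run made earlier |  |
| beta | 20 mM | 14.0 mM |  | at 40 °C until 25 min, from then on at 100 °C | 50 min |
| gamma | 20 mM | 14.0 mM | 70 °C |  | 50 min |
| delta | 20 mM | 14.0 mM | 100 °C |  | 50 min |
| epsilon | 20 mM | 14.0 mM | 40 °C |  | 50 min |

| run | time / min | target / % | starting material / % |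
|---|---|---|---|
| east | 8.00 | 0 | 92.1 |
| east | 20.0 | 4.2 | 81.4 |
| east | 40.0 | 5.0 | 64.8 |
| east | 60.0 | 7.4 | 51.1 |
| north | 1.50 | 2.2 | 67.9 |
| north | 4.00 | 5.2 | 32.6 |
| north | 8.00 | 8.0 | 10.9 |
| north | 12.0 | 6.4 | 2.7 |
| south | 5.00 | 0.5 | 95.4 |
| south | 12.0 | 1.1 | 87.4 |
| south | 25.0 | 4.1 | 76.7 |
| south | 60.0 | 12.1 | 53.7 |

(each reading ± 1 percentage point)

* the flask with the highest amount of target, in percent of the starting material charged ("all alike" if they lie within 1.5 percentage points) (beta / gamma / delta / epsilon / all alike)
* final target, as a percentage of the starting material charged, in beta
* final target, as a percentage of the starting material charged, in gamma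
* final target, as a percentage of the starting material charged, in delta
* final target, as a percentage of the starting material charged, in epsilon

- what is said of target includes crystals
- crystals is a solid; its amount is given per volume of the solution
- what may be going on: starting material -> intermediate; partner + intermediate -> target; intermediate -> side product; crystals <-> target; partner -> decomposed reagent

- The readings looked contradictory: the north run had lost nearly all of its starting material by 12.0 min and showed 6.4% target, whereas the east run had lost half by 60.0 min and showed 7.4%, so twice the turnover gave no more target.
- I therefore worked with the fraction left: the east and south runs, with different charges, still held 51.1% and 53.7% at 60.0 min, so I took the loss as first order, with 0.0112 /min in the east run and 0.277 /min in the north run.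
- These gave an activation energy of 95.8 kJ/mol, the number that carries the fraction left from one temperature to another.
- Dividing target by the fraction gone cleared up the contradiction, because this capture share (the selectivity) read 0.261 in the south run, which had the asked amount of partner, and 0.0658 in the hot north run, lower, where the partner differed as well as the temperature (10 mM against 14 mM).
- I reckoned 7.45% left in gamma and 90.1% left in epsilon, where the south share gave 2.58% target.
- For gamma, the geometric mean of the two shares gave 12.1%, and for delta, the north share gave 6.58%, so I ranked gamma first and took beta as delta.
- The forecast, with 16% for gamma above my figure and 1.6% for epsilon below it, named gamma, gave 8.7% for beta and 8.5% for delta, and held that “Epsilon is limited by conversion and lag”.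
- The flasks gave gamma as the highest, with 7.62% in beta, 17.3% in gamma, 7.39% in delta and 1.60% in epsilon; gamma held 7.86% starting material against my 7.45%, and epsilon 90.7% against my 90.1%.

    starting material → intermediate (k = 8.48 × 10⁻⁴ /s, Ea = 97.0 kJ/mol)
    partner + intermediate → target (k = 0.0792 /M/s, Ea = 61.0 kJ/mol)
    intermediate → side product (k = 0.00104 /s, Ea = 114 kJ/mol)
    crystals ⇌ target, rate k4*(cs4 - [target]) while solid is left; crystals form when [target] > cs4 (solubility = 3.50 mM, k = 0.0141 /s)
    partner → decomposed reagent (k = 8.61 × 10⁻⁴ /s, Ea = 92.0 kJ/mol)
    (constants at 70 °C)

- In epsilon the half-life of the starting material by its passing into intermediate was 5.9 h at 24.4 min, longer than the 50 min of the reading, and intermediate was still being made 2.71 times faster than it was used up at that reading. Carried to a repeat of epsilon at 65 °C, the activation energy gave 20.6% left, and that neighbouring flask held 21.5% starting material beside 17.9% target.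

The earlier runs and the new flask are calculated with constants of no real substance; scatter was added.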